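The target is read as a ring-opened 2-oxabicyclo[2.2.2]oct-5-en-3-one. Labels: C1 is the quaternary carbinol carbon, C7 its CH2O carbon, C2=C3 the ring alkene, C4 the benzoate-bearing ring carbon, C5 and C6 the secondary carbinols (C6 next to C1). Because the C1–C7 and C4–O bonds point to the same face of the six-membered ring, C7 and that oxygen are joined as the lactone bridge, with C2=C3 as the etheno bridge. A single amine-catalysed asymmetric Diels–Alder reaction of 3-hydroxy-2-pyranone with the E enol acetate of formylacetone then makes C1–C6 and C4–C5, closes the carbocycle and sets C1, C4, C5 and C6. Baeyer–Villiger oxidation, lactone reduction, benzoylation and acetate solvolysis finish.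

Key step: step 2

Remark: the C5 oxygen is carried as an acetate so that it matches the acetate the Baeyer–Villiger step makes at C6; the enol acetate is made from but-3-yn-2-one, not through free formylacetone, which self-condenses; and the quinidine-derived catalyst is assumed to open the diene face that leads to the target, the quinine-derived pseudoenantiomer being used otherwise.

Step 1
Reactants: 1 but-3-yn-2-one
Product: 2 (E)-4-acetoxybut-3-en-2-one
Conditions: AcOH (1.1 equiv), DABCO (5 mol %), CH2Cl2, 0 °C → rt
Reagents that add atoms: acetic acid, CC(=O)O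
Why: Amine-catalysed conjugate (oxa-Michael) addition of a carboxylic acid to an ynone, in which reversible addition–elimination through the β-ammonium enone lets the enol ester settle as the conjugated E isomer.

Step 2
Reactants: 3 (3-hydroxy-2H-pyran-2-one) and 2 ((E)-4-acetoxybut-3-en-2-one)
Product: 4 (1R,4R,7S,8S)-8-acetyl-4-hydroxy-3-oxo-2-oxabicyclo[2.2.2]oct-5-en-7-yl acetate
Conditions: 2 (1.5 equiv), 1-[3,5-bis(trifluoromethyl)phenyl]-3-(9-deoxy-epi-quinidin-9-yl)thiourea (10 mol %), TBME, −20 °C; filtration through silica
Reagents that add atoms: none
Why: The quinuclidine nitrogen of the catalyst deprotonates the 3-hydroxyl of 3 and the thiourea hydrogen-bonds the ketone of 2, so that an electron-rich oxido-diene and an activated enone react inside one chiral ion pair; bond formation is polarized, the vinylogous nucleophilic ring carbon next to the ring oxygen (future C4) attacking the β-carbon of 2 (future C5) and the α-carbon of 2 (future C6) closing onto the oxide-bearing carbon (future C1), either as an asynchronous concerted [4+2] addition or as its Michael–aldol equivalent. The closest known reaction type is the amine-base-catalysed Diels–Alder reaction of 3-hydroxy-2-pyranones with enones and acrylates, including its cinchona-catalysed asymmetric form. The carbocycle C1–C6 is closed by a suprafacial [4+2] cycloaddition (read stepwise, a 6-exo-trig aldol of the C6 enolate onto the C1 ketone), and the pyranone ester becomes the lactone bridge of the bicycle. C5 and C6 come out trans because the E geometry of 2 is carried over suprafacially; the acetyl group at C6 should lie syn to the C2=C3 bridge through the endo transition state favoured by the hydrogen-bonded ketone, which puts the C5 acetate syn to the lactone bridge; C1 and C4 are tied to each other by that bridge, and the absolute sense is set by the diene face that the catalyst leaves open. The step needs regiocontrol, secured by the matching polarity of oxido-diene and enone, and endo and facial control, both secured by the two-point binding of the partners to the catalyst.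

Step 3
Reactants: 4 (1R,4R,7S,8S)-8-acetyl-4-hydroxy-3-oxo-2-oxabicyclo[2.2.2]oct-5-en-7-yl acetate
Product: 5 (1R,4R,7R,8S)-4-hydroxy-3-oxo-2-oxabicyclo[2.2.2]oct-5-ene-7,8-diyl diacetate
Conditions: mCPBA (2 equiv), CH2Cl2, 0 °C → rt
Reagents that add atoms: mCPBA (3-chloroperoxybenzoic acid), O=C(OO)c1cccc(Cl)c1
Why: Baeyer–Villiger oxidation, in which the secondary carbon C6 migrates in preference to methyl and with retention, so that the new C6–O bond takes the place and the face of the C6–acetyl bond, while the C2=C3 bridge between two oxygenated bridgeheads is too electron-poor to be epoxidized at a competing rate.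

Step 4
Reactants: 5 (1R,4R,7R,8S)-4-hydroxy-3-oxo-2-oxabicyclo[2.2.2]oct-5-ene-7,8-diyl diacetate
Product: 6 (1S,4R,5R,6S)-5,6-diacetoxy-1-(hydroxymethyl)cyclohex-2-ene-1,4-diol
Conditions: NaBH4 (2 equiv), THF–H2O (9:1), −10 → 0 °C; pH 7 phosphate buffer
Reagents that add atoms: none
Why: Borohydride reduction of an α-hydroxy lactone (the reactivity that turns aldonolactones into alditols): the strained, hydroxyl-activated lactone carbonyl C7 takes up two hydrides and releases the C4 hydroxyl, whereas the unactivated acetates are not reduced and, in a short cold aqueous run, should stay on C5 and C6; no stereocentre is touched.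

Step 5
Reactants: 6 (1S,4R,5R,6S)-5,6-diacetoxy-1-(hydroxymethyl)cyclohex-2-ene-1,4-diol
Product: 7 [(1S,4R,5R,6S)-5,6-diacetoxy-4-(benzoyloxy)-1-hydroxycyclohex-2-en-1-yl]methyl benzoate
Conditions: BzCl (2.3 equiv), pyridine, CH2Cl2, 0 °C
Reagents that add atoms: benzoyl chloride, O=C(Cl)c1ccccc1
Why: Acylation with an acid chloride and pyridine, which should benzoylate the primary C7 and the secondary allylic C4 hydroxyls and leave the hindered tertiary C1 hydroxyl free in the absence of an acyl-transfer catalyst.

Step 6
Reactants: 7 [(1S,4R,5R,6S)-5,6-diacetoxy-4-(benzoyloxy)-1-hydroxycyclohex-2-en-1-yl]methyl benzoate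
Product: 8 [(1S,4R,5S,6S)-4-(benzoyloxy)-1,5,6-trihydroxycyclohex-2-en-1-yl]methyl benzoate
Conditions: HCl (0.5 M) in MeOH, 0 °C → rt
Reagents that add atoms: none
Why: Acid-catalysed transesterification (methanolysis), which removes aliphatic acetates much faster than the conjugated benzoates and, having no alkoxide, gives the C4 benzoate no path to the cis C5 hydroxyl; only acyl–oxygen bonds break, so C5 and C6 keep their configuration.

Compound list
1 | but-3-yn-2-one | CC(=O)C#C | starting material
2 | (E)-4-acetoxybut-3-en-2-one | CC(=O)/C=C/OC(C)=O | intermediate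
3 | 3-hydroxy-2H-pyran-2-one | O=C1OC=CC=C1O | starting material
4 | (1R,4R,7S,8S)-8-acetyl-4-hydroxy-3-oxo-2-oxabicyclo[2.2.2]oct-5-en-7-yl acetate (acetyl syn to the alkene bridge, acetoxy syn to the lactone bridge) | O=C2[C@@]1(O)C=C[C@@H](O2)[C@@H](OC(C)=O)[C@@H]1C(C)=O | intermediate
5 | (1R,4R,7R,8S)-4-hydroxy-3-oxo-2-oxabicyclo[2.2.2]oct-5-ene-7,8-diyl diacetate | O=C2[C@@]1(O)C=C[C@@H](O2)[C@@H](OC(C)=O)[C@@H]1OC(C)=O | intermediate
6 | (1S,4R,5R,6S)-5,6-diacetoxy-1-(hydroxymethyl)cyclohex-2-ene-1,4-diol | OC[C@@]1(O)C=C[C@@H](O)[C@@H](OC(C)=O)[C@@H]1OC(C)=O | intermediate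
7 | [(1S,4R,5R,6S)-5,6-diacetoxy-4-(benzoyloxy)-1-hydroxycyclohex-2-en-1-yl]methyl benzoate | O=C(OC[C@@]1(O)C=C[C@@H](OC(=O)c2ccccc2)[C@@H](OC(C)=O)[C@@H]1OC(C)=O)c1ccccc1 | intermediate
8 | [(1S,4R,5S,6S)-4-(benzoyloxy)-1,5,6-trihydroxycyclohex-2-en-1-yl]methyl benzoate | O=C(OC[C@@]1(O)C=C[C@@H](OC(=O)c2ccccc2)[C@@H](O)[C@@H]1O)c1ccccc1 | target

Total step count: 6. Longest linear sequence: 6 steps (1 → 2 → 4 → 5 → 6 → 7 → 8).

Steps most likely to fail

Step 2. The enol ester 2 is also an acyl donor, so acetyl transfer to the hydroxyl of 3 may compete with cycloaddition. The β-acetoxy ketone may lose acetic acid, and either process protonates the basic catalyst. The cycloaddition may also be slow, or endo and facial control weak. Fallback: the C5 oxygen is brought in as a second acetyl group. (E)-Hex-3-ene-2,5-dione F1 is made from 2,5-dimethylfuran by oxidative ring opening with mCPBA and isomerization of the first-formed Z isomer with a trace of iodine. It is a doubly activated dienophile of the class for which this catalysis is established, and it has neither a leaving group nor a transferable acyl group. Under the conditions of step 2 it should add to 3 to give the trans-7,8-diacetyl lactone F2, for which regiochemistry is no longer an issue. A twofold Baeyer–Villiger oxidation with excess mCPBA then turns both acetyl groups into acetates with retention. The fallback sets out from 3 and returns to the route at 5.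

Step 4. The C5 acetate may migrate to the neighbouring cis C4 alkoxide (or the C6 acetate to C7), or acetate may be partly lost during the reduction, which would scramble the oxygens benzoylated next. Fallback: no ester is kept on C5 and C6 while the C4 and C7 hydroxyls are free. From 5, K2CO3 in MeOH opens the lactone to the methyl ester and removes both acetates, giving the tetrol methyl ester F3. Butane-2,3-dione, trimethyl orthoformate and camphorsulfonic acid in MeOH protect the trans-diequatorial C5/C6 diol as the butane-2,3-diacetal F4; the cis C4/C5 pair and the tertiary C1 hydroxyl do not form this acetal. LiBH4 in THF reduces the α-hydroxy ester to the C7 alcohol F5, BzCl in pyridine gives the dibenzoate F6, and aqueous TFA removes the diacetal. The fallback sets out from 5 and returns to the route at 8.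

Step 3. The peracid may epoxidize the strained C2=C3 bridge, or migration of the electron-poor C6 may be slow. Fallback: the mode of activation is changed from an electrophilic peracid to a silyl peroxide that attacks the Lewis-acid-bound ketone. Bis(trimethylsilyl) peroxide with catalytic SnCl4 in CH2Cl2 at low temperature is a Baeyer–Villiger variant that leaves alkenes untouched. It sets out from 4, returns at 5 and makes no further compound (F0).

Further compounds
F1 | step 2 | (E)-hex-3-ene-2,5-dione | CC(=O)/C=C/C(C)=O
F2 | step 2 | 7,8-diacetyl-4-hydroxy-2-oxabicyclo[2.2.2]oct-5-en-3-one, 8-acetyl syn to the alkene bridge and 7-acetyl syn to the lactone bridge, absolute configuration as in 4 | O=C2[C@@]1(O)C=C[C@@H](O2)[C@@H](C(C)=O)[C@@H]1C(C)=O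
F3 | step 4 | methyl 1,4,5,6-tetrahydroxycyclohex-2-ene-1-carboxylate, ring configuration as in 8 | COC(=O)[C@@]1(O)C=C[C@@H](O)[C@@H](O)[C@@H]1O
F4 | step 4 | 5,6-O-(2,3-dimethoxybutane-2,3-diyl) acetal of F3, methoxy groups axial | COC(=O)[C@@]1(O)C=C[C@@H](O)[C@H]2O[C@](C)(OC)[C@@](C)(OC)O[C@H]12
F5 | step 4 | C7 alcohol from F4 (1-hydroxymethyl-1,4-diol with the C5/C6 diacetal) | OC[C@@]1(O)C=C[C@@H](O)[C@H]2O[C@](C)(OC)[C@@](C)(OC)O[C@H]12
F6 | step 4 | C4,C7-dibenzoate of F5 | O=C(OC[C@@]1(O)C=C[C@@H](OC(=O)c3ccccc3)[C@H]2O[C@](C)(OC)[C@@](C)(OC)O[C@H]12)c1ccccc1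
F0 | step 3 | none | none
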